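**Assumption:** the target SMILES contains no stereocentres (umbilicaric acid is achiral), so there is no enantiomer to select and no stereocontrol is needed.

## Retrosynthetic overview

1. Umbilicaric acid ⇐ global hydrogenolysis of a tri-benzyl-protected tridepside ⇐ esterification of an A–B didepside acid with benzyl orsellinate (ring C).
2. A–B acid ⇐ Pd-catalysed, carboxylate-directed ortho-C–H methylation of the nor-methyl A–B depside acid (new step) ⇐ ring-A acid + allyl 2,4-dihydroxybenzoate.
3. Ring-A acid and ring-C orsellinate ⇐ the same C–H methylation on O-protected 2,4-dihydroxybenzoic acids (only one ortho C–H is free, so regiochemistry is fixed).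
4. All three arenes ⇐ 2,4-dihydroxybenzoic acid ⇐ resorcinol + CO2 (Kolbe–Schmitt); each ring = resorcinol + CO2 + CH3.
5. No ring is constructed; ring A is completed first, ring B is methylated on the A–B ester, ring C is made in parallel and joined last.

## Route

**Step 1**
Reactants: 1 resorcinol
Product: 2 2,4-dihydroxybenzoic acid
Conditions: KHCO3, H2O, CO2 (1 atm), 95 °C then reflux; HCl
Reagents that add atoms: carbon dioxide (as KHCO3/CO2), O=C=O
Why: Kolbe–Schmitt carboxylation of the resorcinol phenoxide occurs at C4 (ortho to one OH, para to the other) to give β-resorcylic acid.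

**Step 2**
Reactants: 2 2,4-dihydroxybenzoic acid
Product: 3 benzyl 4-(benzyloxy)-2-hydroxybenzoate
Conditions: BnBr (2.1 equiv), K2CO3 (2.2 equiv), acetone, reflux
Reagents that add atoms: benzyl bromide, BrCc1ccccc1
Why: Carboxylate alkylation and Williamson etherification of the 4-OH proceed while the 2-OH stays free because it is hydrogen-bonded to the ester carbonyl.

**Step 3**
Reactants: 3 benzyl 4-(benzyloxy)-2-hydroxybenzoate
Product: 4 benzyl 4-(benzyloxy)-2-methoxybenzoate
Conditions: MeI, K2CO3, DMF, 50 °C
Reagents that add atoms: iodomethane, CI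
Why: Williamson O-methylation of the remaining chelated phenol under forcing polar aprotic conditions.

**Step 4**
Reactants: 4 benzyl 4-(benzyloxy)-2-methoxybenzoate
Product: 5 4-(benzyloxy)-2-methoxybenzoic acid
Conditions: KOH, MeOH/THF/H2O, 60 °C; then 1 M HCl
Reagents that add atoms: water (as hydroxide), O
Why: Saponification (BAc2) of the unhindered benzyl ester frees the carboxylic acid needed as directing group; aryl ethers are inert.

**Step 5**
Reactants: 5 4-(benzyloxy)-2-methoxybenzoic acid
Product: 6 4-(benzyloxy)-2-methoxy-6-methylbenzoic acid (ring-A acid)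
Conditions: Pd(OAc)2 (10 mol %), Ac-Ile-OH (20 mol %), MeBF3K (3 equiv), Ag2CO3 (2 equiv), benzoquinone (0.5 equiv), K2HPO4, t-AmOH, 90 °C
Reagents that add atoms: potassium methyltrifluoroborate, C[B-](F)(F)F.[K+]
Why: Carboxylate-directed Pd(II)/Pd(0) ortho-C–H methylation with a methylboron reagent, where C6–H is the only ortho C–H so a single regioisomer forms and over-methylation is impossible.

**Step 6**
Reactants: 2 2,4-dihydroxybenzoic acid
Product: 7 allyl 2,4-dihydroxybenzoate
Conditions: allyl bromide (1.05 equiv), KHCO3 (1.1 equiv), DMF, 40 °C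
Reagents that add atoms: allyl bromide, C=CCBr
Why: Bicarbonate deprotonates only the carboxylic acid, so SN2 alkylation gives the allyl ester with both phenols untouched.

**Step 7**
Reactants: 6 4-(benzyloxy)-2-methoxy-6-methylbenzoic acid; 7 allyl 2,4-dihydroxybenzoate
Product: 8 allyl 4-{[4-(benzyloxy)-2-methoxy-6-methylbenzoyl]oxy}-2-hydroxybenzoate
Conditions: DCC (1.1 equiv), DMAP (0.1 equiv), CH2Cl2, 0 °C to rt
Reagents that add atoms: none
Why: Steglich esterification takes place at the free 4-OH, the chelated 2-OH being far less nucleophilic (standard depside selectivity).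

**Step 8**
Reactants: 8 allyl 4-{[4-(benzyloxy)-2-methoxy-6-methylbenzoyl]oxy}-2-hydroxybenzoate
Product: 9 allyl 2-(benzyloxy)-4-{[4-(benzyloxy)-2-methoxy-6-methylbenzoyl]oxy}benzoate
Conditions: BnBr (1.3 equiv), K2CO3 (1.5 equiv), DMF, 40 °C
Reagents that add atoms: benzyl bromide, BrCc1ccccc1
Why: Williamson benzylation caps the salicylate OH, and the depside ester survives because it is a di-ortho-substituted benzoate shielded from carbonate and phenoxide.

**Step 9**
Reactants: 9 allyl 2-(benzyloxy)-4-{[4-(benzyloxy)-2-methoxy-6-methylbenzoyl]oxy}benzoate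
Product: 10 2-(benzyloxy)-4-{[4-(benzyloxy)-2-methoxy-6-methylbenzoyl]oxy}benzoic acid
Conditions: Pd(PPh3)4 (3 mol %), PhSiH3 (2 equiv), CH2Cl2, rt
Reagents that add atoms: none
Why: Tsuji–Trost deallylation via a π-allyl-Pd intermediate with a non-nucleophilic hydride scavenger unmasks the acid without touching benzyl ethers or the aryl ester.

**Step 10**
Reactants: 10 2-(benzyloxy)-4-{[4-(benzyloxy)-2-methoxy-6-methylbenzoyl]oxy}benzoic acid
Product: 11 2-(benzyloxy)-4-{[4-(benzyloxy)-2-methoxy-6-methylbenzoyl]oxy}-6-methylbenzoic acid (A–B acid)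
Conditions: Pd(OAc)2 (10 mol %), Ac-Ile-OH (20 mol %), MeBF3K (3 equiv), Ag2CO3 (2 equiv), benzoquinone (0.5 equiv), K2HPO4, t-AmOH, 80 °C
Reagents that add atoms: potassium methyltrifluoroborate, C[B-](F)(F)F.[K+]
Why: Proposed new method: carboxylate-directed ortho-C–H methylation on a depside acid, a substrate class carrying a base- and transesterification-sensitive aryl ester on which this reaction has not been shown. The κ1-carboxylate-bound Pd(II) should undergo amino-acid-assisted concerted metalation–deprotonation at the only ortho C–H (ring B C6), then transmetalation from the methylboron reagent, benzoquinone-promoted C(sp2)–C(sp3) reductive elimination and Ag(I) reoxidation. Ring A has no C–H ortho to a directing group, the para-aroyloxy group makes ring B less electron-rich (less prone to protodecarboxylation), and the hindered 2,6-disubstituted benzoate linkage should resist the weak base in a tertiary alcohol. The A-acyl group thereby serves as the ring-B 4-O protecting group. Closest known reaction: Pd(II)-catalysed carboxylate-directed ortho-C–H alkylation of simple benzoic acids with alkylboron reagents (as in steps 5 and 13).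

**Step 11**
Reactants: 2 2,4-dihydroxybenzoic acid
Product: 12 benzyl 2,4-bis(benzyloxy)benzoate
Conditions: BnBr (3.5 equiv), K2CO3 (4 equiv), DMF, 70 °C
Reagents that add atoms: benzyl bromide, BrCc1ccccc1
Why: Exhaustive Williamson/carboxylate benzylation under forcing conditions also alkylates the chelated 2-OH.

**Step 12**
Reactants: 12 benzyl 2,4-bis(benzyloxy)benzoate
Product: 13 2,4-bis(benzyloxy)benzoic acid
Conditions: KOH, MeOH/THF/H2O, reflux; then 1 M HCl
Reagents that add atoms: water (as hydroxide), O
Why: Saponification cleaves only the benzyl ester, leaving both benzyl ethers.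

**Step 13**
Reactants: 13 2,4-bis(benzyloxy)benzoic acid
Product: 14 2,4-bis(benzyloxy)-6-methylbenzoic acid
Conditions: Pd(OAc)2 (10 mol %), Ac-Ile-OH (20 mol %), MeBF3K (3 equiv), Ag2CO3 (2 equiv), benzoquinone (0.5 equiv), K2HPO4, t-AmOH, 90 °C
Reagents that add atoms: potassium methyltrifluoroborate, C[B-](F)(F)F.[K+]
Why: Same carboxylate-directed Pd-catalysed ortho-C–H methylation as step 5, with C6–H the only available ortho position.

**Step 14**
Reactants: 14 2,4-bis(benzyloxy)-6-methylbenzoic acid
Product: 15 orsellinic acid (2,4-dihydroxy-6-methylbenzoic acid)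
Conditions: H2 (1 atm), 10% Pd/C, EtOAc/MeOH, rt (keep below 30 °C)
Reagents that add atoms: none
Why: Hydrogenolysis of both benzyl ethers under neutral, cold conditions avoids the thermal decarboxylation orsellinic acid is prone to.

**Step 15**
Reactants: 15 orsellinic acid
Product: 16 benzyl orsellinate (benzyl 2,4-dihydroxy-6-methylbenzoate)
Conditions: BnBr (1.05 equiv), KHCO3 (1.2 equiv), DMF, rt
Reagents that add atoms: benzyl bromide, BrCc1ccccc1
Why: Bicarbonate-mediated SN2 alkylation is selective for the carboxylate, giving the standard ring-C depside partner with free phenols.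

**Step 16**
Reactants: 11 A–B acid; 16 benzyl orsellinate
Product: 17 benzyl 4-{[2-(benzyloxy)-4-{[4-(benzyloxy)-2-methoxy-6-methylbenzoyl]oxy}-6-methylbenzoyl]oxy}-2-hydroxy-6-methylbenzoate
Conditions: DCC (1.2 equiv), DMAP (0.1 equiv), CH2Cl2/toluene, 0 °C to rt
Reagents that add atoms: none
Why: Steglich depside coupling acylates the free 4-OH of benzyl orsellinate in preference to its chelated 2-OH, as for 2-O-benzyl orsellinic acids generally.

**Step 17**
Reactants: 17 protected tridepside
Product: 18 umbilicaric acid
Conditions: H2 (1 atm), 10% Pd/C, EtOAc, rt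
Reagents that add atoms: none
Why: Global hydrogenolysis removes the two benzyl ethers and the benzyl ester in one operation while both depside aryl ester bonds remain intact.

## Compound list

1 | resorcinol | Oc1cccc(O)c1 | starting material
2 | 2,4-dihydroxybenzoic acid | OC(=O)c1ccc(O)cc1O | intermediate
3 | benzyl 4-(benzyloxy)-2-hydroxybenzoate | O=C(OCc1ccccc1)c1ccc(OCc2ccccc2)cc1O | intermediate
4 | benzyl 4-(benzyloxy)-2-methoxybenzoate | COc1cc(OCc2ccccc2)ccc1C(=O)OCc1ccccc1 | intermediate
5 | 4-(benzyloxy)-2-methoxybenzoic acid | COc1cc(OCc2ccccc2)ccc1C(=O)O | intermediate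
6 | 4-(benzyloxy)-2-methoxy-6-methylbenzoic acid | COc1cc(OCc2ccccc2)cc(C)c1C(=O)O | intermediate
7 | allyl 2,4-dihydroxybenzoate | C=CCOC(=O)c1ccc(O)cc1O | intermediate
8 | allyl 4-{[4-(benzyloxy)-2-methoxy-6-methylbenzoyl]oxy}-2-hydroxybenzoate | COc1cc(OCc2ccccc2)cc(C)c1C(=O)Oc1ccc(C(=O)OCC=C)c(O)c1 | intermediate
9 | allyl 2-(benzyloxy)-4-{[4-(benzyloxy)-2-methoxy-6-methylbenzoyl]oxy}benzoate | COc1cc(OCc2ccccc2)cc(C)c1C(=O)Oc1ccc(C(=O)OCC=C)c(OCc2ccccc2)c1 | intermediate
10 | 2-(benzyloxy)-4-{[4-(benzyloxy)-2-methoxy-6-methylbenzoyl]oxy}benzoic acid | COc1cc(OCc2ccccc2)cc(C)c1C(=O)Oc1ccc(C(=O)O)c(OCc2ccccc2)c1 | intermediate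
11 | 2-(benzyloxy)-4-{[4-(benzyloxy)-2-methoxy-6-methylbenzoyl]oxy}-6-methylbenzoic acid | COc1cc(OCc2ccccc2)cc(C)c1C(=O)Oc1cc(C)c(C(=O)O)c(OCc2ccccc2)c1 | intermediate
12 | benzyl 2,4-bis(benzyloxy)benzoate | O=C(OCc1ccccc1)c1ccc(OCc2ccccc2)cc1OCc1ccccc1 | intermediate
13 | 2,4-bis(benzyloxy)benzoic acid | OC(=O)c1ccc(OCc2ccccc2)cc1OCc1ccccc1 | intermediate
14 | 2,4-bis(benzyloxy)-6-methylbenzoic acid | Cc1cc(OCc2ccccc2)cc(OCc2ccccc2)c1C(=O)O | intermediate
15 | orsellinic acid | Cc1cc(O)cc(O)c1C(=O)O | intermediate
16 | benzyl orsellinate | Cc1cc(O)cc(O)c1C(=O)OCc1ccccc1 | intermediate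
17 | benzyl 4-{[2-(benzyloxy)-4-{[4-(benzyloxy)-2-methoxy-6-methylbenzoyl]oxy}-6-methylbenzoyl]oxy}-2-hydroxy-6-methylbenzoate | COc1cc(OCc2ccccc2)cc(C)c1C(=O)Oc1cc(C)c(C(=O)Oc2cc(C)c(C(=O)OCc3ccccc3)c(O)c2)c(OCc2ccccc2)c1 | intermediate
18 | umbilicaric acid | COc1cc(O)cc(C)c1C(=O)Oc1cc(C)c(C(=O)Oc2cc(C)c(C(=O)O)c(O)c2)c(O)c1 | target

## Summary

**Total step count:** 17

**Longest linear sequence:** 11 steps (1, 2, 3, 4, 5, 7, 8, 9, 10, 16, 17). The ring-C branch (11–15) and the ring-B ester (6) run in parallel.

**Steps most likely to fail:**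

1. **Step 10 (proposed new C–H methylation on the depside acid).** Risks are protodecarboxylation of the electron-rich 2,6-disubstituted product, cleavage of the A–B ester, or poor conversion. Fallback (known chemistry): install the ring-B methyl before depside formation. Esterify orsellinic acid 15 with allyl bromide/KHCO3 to allyl orsellinate, couple with 6 (DCC, 4-OH selective), benzylate the 2-OH, and deallylate with Pd(0) to reach 11.

2. **Step 13 (and the identical step 5): C–H methylation of electron-rich 2,4-dialkoxybenzoic acids.** Risks are Ag/Pd-mediated protodecarboxylation and incomplete conversion. Fallback: abandon C–H functionalisation for the monomers and build the ring de novo by self-condensation of methyl acetoacetate dianion (NaH, n-BuLi, THF) to methyl orsellinate. Saponification gives 15; 4-O-benzylation, 2-O-methylation and saponification give 6.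

3. **Step 16 (acylation with the di-ortho-substituted didepside acid 11).** Risks are slow activation, N-acylurea formation, or attack at the internal depside ester. Fallback: reverse the polarity of the bond formation. O-arylate the carboxylate of 11 with benzyl 2-(benzyloxy)-4-bromo-6-methylbenzoate by Ni/photoredox (or Cu-mediated) carboxylate–aryl bromide C–O coupling, which avoids nucleophilic attack at the hindered acyl carbon. The bromide would come from 3-bromophenol by the same Kolbe–Schmitt, benzylation and C–H methylation sequence.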